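**Retrosynthetic overview**
1. Cassyformin 10 ⇒ bis-silyl ether 9 (fluoride deprotection last) ⇒ aryl aldehyde 8 (Wittig two-carbon extension to the enal).
2. Key disconnection: the O1–C2 bond of the dihydrofuran ring. 8 ⇒ o-hydroxystilbene-type allylic alcohol 7 by a catalytic enantioselective intramolecular hydroalkoxylation that sets C2 and C3.
3. 7 ⇒ 5-iodovanillin 6 + cinnamyl alcohol 5 (Heck reaction makes the C3–C3a bond, no stereocentre).
4. 5 ⇒ 5-hydroxyvanillin 1 (silylation, Wittig, i-Bu2AlH).
5. Ring order: both benzene rings are bought; the dihydrofuran ring is the only ring formed (step 5).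

Assumption: the SMILES is read as (2R,3S), which is the 2,3-trans isomer, and 5-hydroxyvanillin 1 and 5-iodovanillin 6 are taken as catalogue chemicals.

**Route**

Step 1
Reactants: 1 3,4-dihydroxy-5-methoxybenzaldehyde (5-hydroxyvanillin)
Product: 2 3,4-bis(tert-butyldimethylsilyloxy)-5-methoxybenzaldehyde
Conditions: TBSCl (2.5 equiv), imidazole (5 equiv), DMF, rt
Reagents that add atoms: tert-butyldimethylsilyl chloride, CC(C)(C)[Si](C)(C)Cl
Why: Imidazole-promoted O-silylation (silyl ether protection) masks the oxidation-prone catechol as ethers that survive ylides, hydride and palladium and are removed by fluoride at the end; no stereocentre.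

Step 2
Reactants: 2 3,4-bis(tert-butyldimethylsilyloxy)-5-methoxybenzaldehyde
Product: 3 ethyl (E)-3-[3,4-bis(tert-butyldimethylsilyloxy)-5-methoxyphenyl]prop-2-enoate
Conditions: Ph3P=CHCO2Et (1.2 equiv), toluene, 80 °C
Reagents that add atoms: ethyl (triphenylphosphoranylidene)acetate, CCOC(=O)C=P(c1ccccc1)(c1ccccc1)c1ccccc1
Why: Wittig olefination with a stabilised ylide gives the (E)-enoate under neutral conditions that leave the aryl silyl ethers intact.

Step 3
Reactants: 3 ethyl (E)-3-[3,4-bis(tert-butyldimethylsilyloxy)-5-methoxyphenyl]prop-2-enoate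
Product: 5 (E)-3-[3,4-bis(tert-butyldimethylsilyloxy)-5-methoxyphenyl]prop-2-en-1-ol, via bis-silyl cinnamaldehyde 4 (not isolated)
Conditions: i-Bu2AlH (2.5 equiv), CH2Cl2, −78 to 0 °C; aq. potassium sodium tartrate work-up
Reagents that add atoms: none
Why: i-Bu2AlH 1,2-reduction of the enoate runs through enal 4 to the allylic alcohol without touching the alkene or the silyl ethers.

Step 4
Reactants: 5 (E)-3-[3,4-bis(tert-butyldimethylsilyloxy)-5-methoxyphenyl]prop-2-en-1-ol; 6 4-hydroxy-3-iodo-5-methoxybenzaldehyde (5-iodovanillin)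
Product: 7 3-[(1Z)-1-[3,4-bis(tert-butyldimethylsilyloxy)-5-methoxyphenyl]-3-hydroxyprop-1-en-2-yl]-4-hydroxy-5-methoxybenzaldehyde
Conditions: Pd(OAc)2 (5 mol %), n-Bu4NCl (1 equiv), NaHCO3 (2.5 equiv), DMF, 70 °C
Reagents that add atoms: none
Why: Mizoroki–Heck reaction under ligand-free Jeffery conditions: syn carbopalladation puts the aryl group on the carbon remote from the electron-rich arene (palladium benzylic), and syn β-hydride elimination gives the (Z)-alkene with the two aryl groups trans; the chloride-rich neutral medium and base quench of the palladium hydride leave the free phenol unreacted, so ring closure is kept for step 5.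

Step 5
Reactants: 7 3-[(1Z)-1-[3,4-bis(tert-butyldimethylsilyloxy)-5-methoxyphenyl]-3-hydroxyprop-1-en-2-yl]-4-hydroxy-5-methoxybenzaldehyde
Product: 8 (2R,3S)-2-[3,4-bis(tert-butyldimethylsilyloxy)-5-methoxyphenyl]-3-(hydroxymethyl)-7-methoxy-2,3-dihydro-1-benzofuran-5-carbaldehyde
Conditions: Pd2(dba)3 (2.5 mol %), DTBM-SEGPHOS (6 mol %; the enantiomer that gives (2R,3S)-8), (PhO)2P(O)OH (5 mol %), toluene, 40 °C
Reagents that add atoms: none
Why: Proposed new method: a cationic chiral bisphosphine palladium hydride (divalent palladium, formed from the zerovalent palladium precursor and the phosphoric acid) adds syn across the (Z)-alkene and delivers hydride under ligand control to the Re face of the alkene carbon carrying ring B (this gives 3S); the resulting η3-benzylpalladium species is the one that released 7 in step 4 (microscopic reverse of β-hydride elimination), and with no halide or stoichiometric base present the neighbouring phenol captures the benzylic carbon to form the O1–C2 bond, closing to the 2,3-trans ring (aryl anti to CH2OH, also the thermodynamic isomer) so that 3S relays to 2R; the closest known reaction types are palladium-hydride hydroamination of vinylarenes through η3-benzyl intermediates and the C–O ring closure of oxy-Heck annulations; a check by chiral HPLC on the first run settles the choice of ligand hand.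

Step 6
Reactants: 8 (2R,3S)-2-[3,4-bis(tert-butyldimethylsilyloxy)-5-methoxyphenyl]-3-(hydroxymethyl)-7-methoxy-2,3-dihydro-1-benzofuran-5-carbaldehyde
Product: 9 (E)-3-[(2R,3S)-2-[3,4-bis(tert-butyldimethylsilyloxy)-5-methoxyphenyl]-3-(hydroxymethyl)-7-methoxy-2,3-dihydro-1-benzofuran-5-yl]prop-2-enal
Conditions: Ph3P=CHCHO (1.3 equiv), toluene, 80 °C
Reagents that add atoms: (triphenylphosphoranylidene)acetaldehyde, O=CC=P(c1ccccc1)(c1ccccc1)c1ccccc1
Why: Wittig two-carbon homologation with the stabilised formylmethylene ylide gives the (E)-enal under neutral conditions that tolerate the free primary alcohol and cannot epimerise C2 or C3.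

Step 7
Reactants: 9 (E)-3-[(2R,3S)-2-[3,4-bis(tert-butyldimethylsilyloxy)-5-methoxyphenyl]-3-(hydroxymethyl)-7-methoxy-2,3-dihydro-1-benzofuran-5-yl]prop-2-enal
Product: 10 cassyformin, (E)-3-[(2R,3S)-2-(3,4-dihydroxy-5-methoxyphenyl)-3-(hydroxymethyl)-7-methoxy-2,3-dihydro-1-benzofuran-5-yl]prop-2-enal
Conditions: KHF2 (3 equiv), MeOH, rt, under argon
Reagents that add atoms: none
Why: Fluoride cleavage of the phenolic silyl ethers with mildly acidic KHF2 frees the catechol without base that could add to the enal or open the benzylic ether, so both stereocentres stay untouched.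

**Compound list**
1 | 3,4-dihydroxy-5-methoxybenzaldehyde (5-hydroxyvanillin) | COc1cc(C=O)cc(O)c1O | starting material
2 | 3,4-bis(tert-butyldimethylsilyloxy)-5-methoxybenzaldehyde | COc1cc(C=O)cc(O[Si](C)(C)C(C)(C)C)c1O[Si](C)(C)C(C)(C)C | intermediate
3 | ethyl (E)-3-[3,4-bis(tert-butyldimethylsilyloxy)-5-methoxyphenyl]prop-2-enoate | CCOC(=O)/C=C/c1cc(OC)c(O[Si](C)(C)C(C)(C)C)c(O[Si](C)(C)C(C)(C)C)c1 | intermediate
4 | (E)-3-[3,4-bis(tert-butyldimethylsilyloxy)-5-methoxyphenyl]prop-2-enal (bis-silyl cinnamaldehyde, not isolated) | O=C/C=C/c1cc(OC)c(O[Si](C)(C)C(C)(C)C)c(O[Si](C)(C)C(C)(C)C)c1 | intermediate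
5 | (E)-3-[3,4-bis(tert-butyldimethylsilyloxy)-5-methoxyphenyl]prop-2-en-1-ol | OC/C=C/c1cc(OC)c(O[Si](C)(C)C(C)(C)C)c(O[Si](C)(C)C(C)(C)C)c1 | intermediate
6 | 4-hydroxy-3-iodo-5-methoxybenzaldehyde (5-iodovanillin) | COc1cc(C=O)cc(I)c1O | starting material
7 | 3-[(1Z)-1-[3,4-bis(tert-butyldimethylsilyloxy)-5-methoxyphenyl]-3-hydroxyprop-1-en-2-yl]-4-hydroxy-5-methoxybenzaldehyde | OC/C(c1cc(C=O)cc(OC)c1O)=C\c1cc(OC)c(O[Si](C)(C)C(C)(C)C)c(O[Si](C)(C)C(C)(C)C)c1 | intermediate
8 | (2R,3S)-2-[3,4-bis(tert-butyldimethylsilyloxy)-5-methoxyphenyl]-3-(hydroxymethyl)-7-methoxy-2,3-dihydro-1-benzofuran-5-carbaldehyde | COc1cc([C@@H]2Oc3c(OC)cc(C=O)cc3[C@H]2CO)cc(O[Si](C)(C)C(C)(C)C)c1O[Si](C)(C)C(C)(C)C | intermediate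
9 | (E)-3-[(2R,3S)-2-[3,4-bis(tert-butyldimethylsilyloxy)-5-methoxyphenyl]-3-(hydroxymethyl)-7-methoxy-2,3-dihydro-1-benzofuran-5-yl]prop-2-enal | COc1cc([C@@H]2Oc3c(OC)cc(/C=C/C=O)cc3[C@H]2CO)cc(O[Si](C)(C)C(C)(C)C)c1O[Si](C)(C)C(C)(C)C | intermediate
10 | cassyformin, (E)-3-[(2R,3S)-2-(3,4-dihydroxy-5-methoxyphenyl)-3-(hydroxymethyl)-7-methoxy-2,3-dihydro-1-benzofuran-5-yl]prop-2-enal | COc1cc([C@@H]2Oc3c(OC)cc(/C=C/C=O)cc3[C@H]2CO)cc(O)c1O | target

**Step count and risks**

Total step count: 7. Longest linear sequence: 7 steps (1 to 10); 6 joins at step 4.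

The three steps most likely to fail:

Step 5, the proposed new hydroalkoxylation. The risks are slow hydropalladation of the hindered trisubstituted alkene, palladium-hydride isomerisation of the allylic alcohol to the saturated aldehyde, acid-assisted ionisation of the allylic alcohol, and insufficient ee. The fallback uses known chemistry and a different approach: C3 is set by hydrogenation and the C–O bond is closed oxidatively under substrate control. It sets out from 7. Iridium-catalysed asymmetric hydrogenation of the trisubstituted allylic alcohol ([Ir(cod)(tBu-PHOX)]BArF, H2 50 bar, CH2Cl2, rt, with the ligand enantiomer chosen for Re-face addition at the ring-B-bearing carbon) gives (S)-3-[3,4-bis(tert-butyldimethylsilyloxy)-5-methoxyphenyl]-2-(5-formyl-2-hydroxy-3-methoxyphenyl)propan-1-ol F1. DDQ (CH2Cl2, 0 °C) then oxidises the electron-rich benzylic CH2 to the quinone-methide-type cation, which the phenol traps anti to the CH2OH group. The fallback comes back to the route at 8.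

Step 4, the Heck coupling. The risks are arylation at the benzylic carbon (directed by the free hydroxyl), premature racemic ring closure of the product, and redox isomerisation of 5. The fallback changes the approach to an annulation in the cationic manifold followed by resolution. It sets out from 5 and 6. The known silver-promoted palladium oxyarylation of o-iodophenols with conjugated alkenes (Pd(OAc)2, Ag2CO3, acetone, 56 °C) abstracts iodide, which enforces benzylic palladium and immediate C–O closure. It gives racemic trans material, that is 8 together with (2S,3R)-2-[3,4-bis(tert-butyldimethylsilyloxy)-5-methoxyphenyl]-3-(hydroxymethyl)-7-methoxy-2,3-dihydro-1-benzofuran-5-carbaldehyde F2, which preparative chiral SFC removes. The fallback comes back to the route at 8, at the cost of half the material.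

Step 6, the Wittig reaction with the formylmethylene ylide. The risks are slow reaction of the electron-rich aldehyde and a second olefination of the product enal to the dienal. The fallback changes the approach to ester-level homologation and redox adjustment. It sets out from 8. Wittig reaction with Ph3P=CHCO2Et (toluene, 80 °C) gives ethyl (E)-3-[(2R,3S)-2-[3,4-bis(tert-butyldimethylsilyloxy)-5-methoxyphenyl]-3-(hydroxymethyl)-7-methoxy-2,3-dihydro-1-benzofuran-5-yl]prop-2-enoate F3. i-Bu2AlH (CH2Cl2, −78 °C) gives (E)-3-[(2R,3S)-2-[3,4-bis(tert-butyldimethylsilyloxy)-5-methoxyphenyl]-3-(hydroxymethyl)-7-methoxy-2,3-dihydro-1-benzofuran-5-yl]prop-2-en-1-ol F4. MnO2 (CH2Cl2, rt) oxidises only the allylic alcohol and leaves the saturated primary alcohol. The fallback comes back to the route at 9.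

**Further compounds**
F1 | step 5 | (S)-3-[3,4-bis(tert-butyldimethylsilyloxy)-5-methoxyphenyl]-2-(5-formyl-2-hydroxy-3-methoxyphenyl)propan-1-ol | O=Cc1cc(OC)c(O)c(c1)[C@H](Cc1cc(OC)c(O[Si](C)(C)C(C)(C)C)c(O[Si](C)(C)C(C)(C)C)c1)CO
F2 | step 4 | (2S,3R)-2-[3,4-bis(tert-butyldimethylsilyloxy)-5-methoxyphenyl]-3-(hydroxymethyl)-7-methoxy-2,3-dihydro-1-benzofuran-5-carbaldehyde | COc1cc([C@H]2Oc3c(OC)cc(C=O)cc3[C@@H]2CO)cc(O[Si](C)(C)C(C)(C)C)c1O[Si](C)(C)C(C)(C)C
F3 | step 6 | ethyl (E)-3-[(2R,3S)-2-[3,4-bis(tert-butyldimethylsilyloxy)-5-methoxyphenyl]-3-(hydroxymethyl)-7-methoxy-2,3-dihydro-1-benzofuran-5-yl]prop-2-enoate | COc1cc([C@@H]2Oc3c(OC)cc(/C=C/C(=O)OCC)cc3[C@H]2CO)cc(O[Si](C)(C)C(C)(C)C)c1O[Si](C)(C)C(C)(C)C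
F4 | step 6 | (E)-3-[(2R,3S)-2-[3,4-bis(tert-butyldimethylsilyloxy)-5-methoxyphenyl]-3-(hydroxymethyl)-7-methoxy-2,3-dihydro-1-benzofuran-5-yl]prop-2-en-1-ol | COc1cc([C@@H]2Oc3c(OC)cc(/C=C/CO)cc3[C@H]2CO)cc(O[Si](C)(C)C(C)(C)C)c1O[Si](C)(C)C(C)(C)C
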